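**Plan**

- Retrosynthesis first removes the two benzyl groups (ring A phenol ether, ring B carboxyl ester), then cuts ring B at C1–C2 and C5–C6, and finally cuts the depside C(=O)–O bond at the stage of an open-chain enol ester.
- The feature that allows this is the pattern on ring B: carboxyl at C1, methoxy at C2, the depside oxygen at C4, pentyl at C6. C2 maps onto a ketene-acetal carbon, C4 onto an enol-ester carbon, and C1/C6 onto the two alkyne carbons of an oct-2-ynoate.
- Forward, ring A comes ready-made from olivetol (formylation, 4-O-benzylation, 2-O-methylation, oxidation, acid chloride). The C4 ketene-acetal enone comes from acetyl chloride and vinylidene chloride.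
- The ring A acyl group is put on the enolate oxygen of the enone. Ring B then arises in one Diels–Alder/aromatization with benzyl oct-2-ynoate, and hydrogenolysis frees the phenol and the acid.
- The target has no stereocentre and no stereogenic double bond. Only regiochemistry must be controlled: by the chelated 2-hydroxyl in the benzylation and by polarity matching in the cycloaddition.

Key step: step 10

Remark: enone 12 and diene 16 are hydrolytically labile ketene acetals; it is assumed that both are handled under argon with non-aqueous work-up and that 16 is used without chromatography.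

**Route**

Step 1
Reactants: 1 olivetol (5-pentylbenzene-1,3-diol)
Product: 3 2,4-dihydroxy-6-pentylbenzaldehyde, via aryliminium chloride 2 (not isolated)
Conditions: POCl3, DMF, 0 °C → rt; then H2O, 50 °C
Reagents that add atoms: N,N-dimethylformamide CN(C)C=O; water O
Why: Vilsmeier–Haack formylation, which on 5-alkylresorcinols is known to occur para to one hydroxyl and ortho to the other rather than between the two hydroxyls, followed by hydrolysis of the iminium salt to the aldehyde.

Step 2
Reactants: 3 2,4-dihydroxy-6-pentylbenzaldehyde
Product: 4 4-(benzyloxy)-2-hydroxy-6-pentylbenzaldehyde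
Conditions: BnBr (1.1 equiv), NaHCO3, MeCN, 80 °C
Reagents that add atoms: benzyl bromide BrCc1ccccc1
Why: Williamson ether synthesis under weak base, selective for the 4-hydroxyl because the 2-hydroxyl is tied up in a hydrogen bond to the formyl group and is less acidic and less nucleophilic.

Step 3
Reactants: 4 4-(benzyloxy)-2-hydroxy-6-pentylbenzaldehyde
Product: 5 4-(benzyloxy)-2-methoxy-6-pentylbenzaldehyde
Conditions: MeI, K2CO3, DMF, rt
Reagents that add atoms: iodomethane CI
Why: Williamson methylation of the remaining chelated phenol, which the stronger base in a polar aprotic solvent should deprotonate and alkylate cleanly.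

Step 4
Reactants: 5 4-(benzyloxy)-2-methoxy-6-pentylbenzaldehyde
Product: 6 4-(benzyloxy)-2-methoxy-6-pentylbenzoic acid
Conditions: NaClO2, NaH2PO4, 2-methylbut-2-ene (excess), t-BuOH/H2O, rt
Reagents that add atoms: sodium chlorite [Na+].[O-]Cl=O
Why: Pinnick oxidation, in which chlorous acid converts the aldehyde to the acid while the alkene scavenger removes hypochlorous acid before it can chlorinate the electron-rich ring; the benzyl ether is unaffected.

Step 5
Reactants: 6 4-(benzyloxy)-2-methoxy-6-pentylbenzoic acid
Product: 7 4-(benzyloxy)-2-methoxy-6-pentylbenzoyl chloride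
Conditions: (COCl)2, DMF (cat.), CH2Cl2, 0 °C → rt; evaporation
Reagents that add atoms: oxalyl chloride O=C(Cl)C(=O)Cl
Why: Acid chloride formation through the catalytic chloroiminium (Vilsmeier-type) pathway, mild and neutral enough to leave both aryl ethers intact.

Step 6
Reactants: 8 acetyl chloride; 9 vinylidene chloride (1,1-dichloroethene)
Product: 11 4,4-dichlorobut-3-en-2-one, via 4,4,4-trichlorobutan-2-one 10 (not isolated)
Conditions: AlCl3, CH2Cl2, 0 °C → rt; ice/aq HCl; distillation (− HCl)
Reagents that add atoms: none
Why: Friedel–Crafts-type (Kondakov) acylation of an alkene, in which the acylium ion adds to the CH2 terminus of the dichloroalkene, chloride captures the cation, and the β-chloro ketone loses HCl on heating to give the conjugated dichlorovinyl ketone.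

Step 7
Reactants: 11 4,4-dichlorobut-3-en-2-one
Product: 12 4,4-dimethoxybut-3-en-2-one
Conditions: NaOMe (2.1 equiv), MeOH, 0 °C → rt; filtration, distillation
Reagents that add atoms: sodium methoxide [Na+].[O-]C
Why: Two successive conjugate addition–elimination steps (nucleophilic vinylic substitution) by methoxide at the β-carbon of the dichlorovinyl ketone should give the acyl ketene acetal.

Step 8
Reactants: 13 oct-2-ynoic acid
Product: 14 benzyl oct-2-ynoate
Conditions: BnBr, KHCO3, DMF, rt
Reagents that add atoms: benzyl bromide BrCc1ccccc1
Why: SN2 O-alkylation of the carboxylate, chosen over carbodiimide/amine-catalysed esterification so that no nucleophilic catalyst can add to the ynoate and no base strong enough to isomerize it is present.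

Step 9
Reactants: 12 4,4-dimethoxybut-3-en-2-one; 7 4-(benzyloxy)-2-methoxy-6-pentylbenzoyl chloride
Product: 16 4,4-dimethoxybuta-1,3-dien-2-yl 4-(benzyloxy)-2-methoxy-6-pentylbenzoate, via potassium dienolate 15 (not isolated)
Conditions: KN(SiMe3)2, THF, −78 °C; then added to 7, THF, −78 → 0 °C; pentane, filtration under Ar, evaporation
Reagents that add atoms: none
Why: Enol ester formation by O-acylation of a ketone enolate, where the methyl group is the only acidic site of 12 and the loose potassium ion pair together with the hard, doubly ortho-substituted aroyl chloride should direct attack through oxygen.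

Step 10
Reactants: 16 4,4-dimethoxybuta-1,3-dien-2-yl 4-(benzyloxy)-2-methoxy-6-pentylbenzoate; 14 benzyl oct-2-ynoate
Product: 18 benzyl 4-{[4-(benzyloxy)-2-methoxy-6-pentylbenzoyl]oxy}-2-methoxy-6-pentylbenzoate, via cyclohexadiene ketal 17 (not isolated)
Conditions: 14 (2–3 equiv), toluene, 120 °C, sealed tube, Ar; then SiO2, CH2Cl2, rt
Reagents that add atoms: none
Why: On heating, the electron-rich diene 16 and the electron-poor ynoate 14 should combine in a normal-electron-demand, concerted but strongly asynchronous Diels–Alder reaction in which bonding between the diene CH2 terminus and the pentyl-bearing β-carbon of 14 runs ahead of bonding between the ketene-acetal carbon and the α-carbon. Ring B thus closes in a single intermolecular (4+2) event, four carbons coming from the diene and two from the alkyne, to give the 1,4-cyclohexadiene ketal 17 with the new C5–C6 and C1–C2 bonds, and 17 then aromatizes by 1,4-elimination of methanol from the ketal carbon and the ring CH2, thermally or on silica gel. The closest known reaction type is the cycloaddition–aromatization of 1,1-dialkoxy-3-silyloxybuta-1,3-dienes (Brassard-type dienes) with alk-2-ynoates, and 2-acyloxybuta-1,3-dienes are likewise established Diels–Alder dienes, so the two features are merely combined in one diene. No stereocentre is created, and both sp3 ring carbons of 17 disappear on aromatization. Regioselectivity is the only selectivity required and the diene secures it: the two methoxy groups and the C3 ester oxygen all place the largest HOMO coefficient on the terminal CH2, which pairs with the β-carbon of the ynoate, so that the benzyl ester ends up flanked by methoxy and pentyl with the aroyloxy group para to it. The benzyl ether, both ester types and the enol-ester link should tolerate neutral, anhydrous heating, and the excess of 14 keeps the bimolecular step ahead of diene decomposition.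

Step 11
Reactants: 18 benzyl 4-{[4-(benzyloxy)-2-methoxy-6-pentylbenzoyl]oxy}-2-methoxy-6-pentylbenzoate
Product: 19 4-O-demethylplanaic acid (4-[(4-hydroxy-2-methoxy-6-pentylbenzoyl)oxy]-2-methoxy-6-pentylbenzoic acid)
Conditions: H2 (1 atm), Pd/C (10 wt% Pd), EtOAc, rt
Reagents that add atoms: none
Why: Catalytic hydrogenolysis cleaves the benzyl ether and the benzyl ester in one operation, while the aryl ester of the depside, the methyl ethers and the arenes are inert under these neutral conditions.

**Compound list**

1 | olivetol (5-pentylbenzene-1,3-diol) | CCCCCc1cc(O)cc(O)c1 | starting material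
2 | (2,4-dihydroxy-6-pentylbenzylidene)dimethyliminium chloride | CCCCCc1cc(O)cc(O)c1C=[N+](C)C.[Cl-] | intermediate
3 | 2,4-dihydroxy-6-pentylbenzaldehyde | CCCCCc1cc(O)cc(O)c1C=O | intermediate
4 | 4-(benzyloxy)-2-hydroxy-6-pentylbenzaldehyde | CCCCCc1cc(OCc2ccccc2)cc(O)c1C=O | intermediate
5 | 4-(benzyloxy)-2-methoxy-6-pentylbenzaldehyde | CCCCCc1cc(OCc2ccccc2)cc(OC)c1C=O | intermediate
6 | 4-(benzyloxy)-2-methoxy-6-pentylbenzoic acid | CCCCCc1cc(OCc2ccccc2)cc(OC)c1C(=O)O | intermediate
7 | 4-(benzyloxy)-2-methoxy-6-pentylbenzoyl chloride | CCCCCc1cc(OCc2ccccc2)cc(OC)c1C(=O)Cl | intermediate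
8 | acetyl chloride | CC(=O)Cl | starting material
9 | vinylidene chloride (1,1-dichloroethene) | C=C(Cl)Cl | starting material
10 | 4,4,4-trichlorobutan-2-one | CC(=O)CC(Cl)(Cl)Cl | intermediate
11 | 4,4-dichlorobut-3-en-2-one | CC(=O)C=C(Cl)Cl | intermediate
12 | 4,4-dimethoxybut-3-en-2-one | CC(=O)C=C(OC)OC | intermediate
13 | oct-2-ynoic acid | CCCCCC#CC(=O)O | starting material
14 | benzyl oct-2-ynoate | CCCCCC#CC(=O)OCc1ccccc1 | intermediate
15 | potassium 4,4-dimethoxybuta-1,3-dien-2-olate | C=C([O-])C=C(OC)OC.[K+] | intermediate
16 | 4,4-dimethoxybuta-1,3-dien-2-yl 4-(benzyloxy)-2-methoxy-6-pentylbenzoate | C=C(OC(=O)c1c(CCCCC)cc(OCc2ccccc2)cc1OC)C=C(OC)OC | intermediate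
17 | benzyl 4-{[4-(benzyloxy)-2-methoxy-6-pentylbenzoyl]oxy}-6,6-dimethoxy-2-pentylcyclohexa-1,4-diene-1-carboxylate | CCCCCC1=C(C(=O)OCc2ccccc2)C(OC)(OC)C=C(OC(=O)c2c(CCCCC)cc(OCc3ccccc3)cc2OC)C1 | intermediate
18 | benzyl 4-{[4-(benzyloxy)-2-methoxy-6-pentylbenzoyl]oxy}-2-methoxy-6-pentylbenzoate | CCCCCc1cc(OC(=O)c2c(CCCCC)cc(OCc3ccccc3)cc2OC)cc(OC)c1C(=O)OCc1ccccc1 | intermediate
19 | 4-O-demethylplanaic acid | CCCCCc1cc(OC(=O)c2c(CCCCC)cc(O)cc2OC)cc(OC)c1C(=O)O | target

**Step count**

Total: 11 steps. Longest linear sequence: 8 steps (steps 1, 2, 3, 4, 5, 9, 10, 11 from olivetol).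

**Steps most likely to fail**

Step 10. The cycloaddition may be too slow, because the acyloxy group at the diene C3 donates less than a silyloxy group and the ynoate β-carbon carries an alkyl chain. Diene 16 could then polymerize or be hydrolysed by adventitious water before it is consumed. The fallback sets out from 16 and replaces the alkyne by its allene isomer. Hexanoyl chloride, benzyl (triphenylphosphoranylidene)acetate and Et3N in CH2Cl2 at 0 °C → rt (Wittig olefination of the ketene formed in the flask) should give racemic benzyl octa-2,3-dienoate F1. The α,β-double bond of an allenoate is a far better dienophile and is known to add to 1,1-dialkoxy-3-oxy dienes near room temperature with the same orientation. With 16 in toluene at rt to 60 °C it should give the pentylidene-cyclohexene cycloadduct F2, not isolated. On silica gel or with a trace of acid, F2 should lose methanol and shift the exocyclic double bond into the ring, rejoining the route at 18.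

Step 9. The ambident dienolate may be acylated at its terminal carbon, the product may transfer its acyl group to unreacted enolate, or the ketene acetal may hydrolyse during isolation. The fallback sets out from enone 12 and acid 6 and returns at 16. Enone 12 is converted with LiN(i-Pr)2 in THF at −78 °C and Me3SiCl into distillable 1,1-dimethoxy-3-(trimethylsilyloxy)buta-1,3-diene F3. Acid 6 is converted with cyanuric fluoride and pyridine in CH2Cl2 into 4-(benzyloxy)-2-methoxy-6-pentylbenzoyl fluoride F4. Fluoride-catalysed O-acylation of the silyl enol ether by the acyl fluoride (KF with 18-crown-6, THF, rt) should then give 16. The only co-product is a volatile fluorosilane, so no aqueous work-up is needed.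

Step 7. Methoxide or methanol may add to the acyl ketene acetal to give the ortho ester, the second substitution may stall at the chloro(methoxy)vinyl ketone, or the product may hydrolyse to methyl acetoacetate on work-up. The fallback sets out from acetyl chloride 8 and returns at 12. Commercial 1,1-dimethoxyethene (two equivalents, the second serving as HCl acceptor) is C-acylated in Et2O at 0 °C → rt, a known acylation of ketene acetals that needs neither base nor water, and 12 is distilled. This fallback makes no compound outside the compound list (entry F0).

**Further compounds**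

F1 | step 10 | benzyl octa-2,3-dienoate (racemic) | CCCCC=C=CC(=O)OCc1ccccc1
F2 | step 10 | benzyl 4-{[4-(benzyloxy)-2-methoxy-6-pentylbenzoyl]oxy}-2,2-dimethoxy-6-pentylidenecyclohex-3-ene-1-carboxylate (isomer mixture, not isolated) | CCCCC=C1CC(OC(=O)c2c(CCCCC)cc(OCc3ccccc3)cc2OC)=CC(OC)(OC)C1C(=O)OCc1ccccc1
F3 | step 9 | 1,1-dimethoxy-3-(trimethylsilyloxy)buta-1,3-diene | C=C(O[Si](C)(C)C)C=C(OC)OC
F4 | step 9 | 4-(benzyloxy)-2-methoxy-6-pentylbenzoyl fluoride | CCCCCc1cc(OCc2ccccc2)cc(OC)c1C(F)=O
F0 | step 7 | none | none
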